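What is left of the two substrates is best held as one number, which stands at 0.942 in the last maple readings: the gap, ln([right-handed substrate]/[left-handed substrate]). With a steady selectivity factor, the gap grows in step with the exposure: [partner] times [working catalyst], summed over time.

the same everywhere: left-handed substrate 0.039 M; right-handed substrate 0.039 M; partner 0.117 M; impurity 80 µM; added ligand 0.78 mM

|  | free catalyst | remark | time |
|---|---|---|---|
| maple | 0.095 mM | run made earlier |  |
| larch | 0.38 mM | run made earlier |  |
| flask | 0.19 mM |  | 3.0 min |

| run | time / min | right-handed substrate / % | left-handed substrate / % | left-handed product / % |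
|---|---|---|---|---|
| maple | 0.250 | 47.8 | 31.2 | 18.7 |
| maple | 0.417 | 49.0 | 27.6 | 23.2 |
| maple | 0.833 | 48.5 | 24.2 | 26.5 |
| maple | 1.50 | 45.6 | 20.7 | 28.4 |
| maple | 3.00 | 44.9 | 17.5 | 33.1 |
| larch | 0.667 | 36.9 | 1.3 | 49.1 |
| larch | 1.33 | 32.5 | 0 | 50.1 |
| larch | 2.00 | 31.6 | 0 | 48.9 |
| larch | 2.50 | 27.9 | 1.5 | 50.6 |
| larch | 3.00 | 27.4 | 1.0 | 49.6 |

(standard deviation of a reading: 1 percentage point)

- free catalyst is single-handed; left-handed substrate and right-handed substrate are mirror images of each other, charged as a racemate, each of them at the stated concentration

- whether the excess of right-handed substrate over left-handed substrate among what is left of the two reaches 80% by 3.0 min (no / yes)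
- the highest excess of right-handed substrate over left-handed substrate among what is left of the two up to 3.0 min

**Gap needed.** An excess of 80% means a ratio of 9.00, so a gap of 2.20, which is 2.33 times maple's.

**Two extremes.** Taking the fall of [partner] as alike in the runs, if the gap simply follows the catalyst charge, the flask reaches 1.88, less than needed, an excess of 73.6%. If the impurity instead removes its own amount of catalyst, the working charge gives a multiple of 7.33, a gap of 6.91 and an excess of 99.8%.

**Larch between.** In larch the left-handed substrate sits at the scatter, but the loss of right-handed substrate, ln(0.5/fraction left), still reads the same exposure. It is 5.59 times maple's, against 4.00 and 20.0 from the extremes. My reading is a fixed loss of 32.9 µM of catalyst, so a flask gap of 2.38 and an excess of 83.1%.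

**The forecast.** It says yes, with a top of 82%, “only a marginal yes”.

**Flask result.** The flask answers yes: the excess tops out at 93.4% and reaches 80% at 1.13 min.

    partner + free catalyst + left-handed substrate → free catalyst + left-handed product (k = 8800 M⁻² s⁻¹)
    free catalyst + impurity → spent catalyst (k = 2100 M⁻¹ s⁻¹)
    free catalyst + added ligand ⇌ idle complex, settled at all times (K = 1100 M⁻¹)
    free catalyst ⇌ dormant form (K = 14.0, k = 0.0210 s⁻¹)
    partner + free catalyst + right-handed substrate → free catalyst + right-handed product (k = 620 M⁻² s⁻¹)

**Gap again.** That top is a gap of 3.37, which is 3.58 times maple's, above the lower multiple and below the upper one. With twice the flask's free catalyst, the excess at the end of the run is 99.9%, a gap of 7.93, or 8.41 times maple's.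

The earlier runs and the new flask are calculated with made-up constants, noise included.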